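**Retrosynthetic overview**
- Ring B's hydroxy-isopropyl enone is unveiled last: singlet-oxygen ene reaction of a 7(11)-en-8-one, itself made by oxidative 1,3-transposition of a tertiary allylic alcohol; the (R)-2-methylbutanoate goes on C-3 just before.
- Ring A (formed second): intramolecular aldol condensation of a keto aldehyde; 4α-OH by α′-enolate hydroxylation, 3β-OH by hydride reduction.
- Ring B (formed first, key step): Diels–Alder reaction of an (E)-2-methyl enal with a 2-substituted butadiene, which sets C-10 and C-5 from the allylic stereocentre of the enal.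
- That stereocentre comes from methyl (R)-3-hydroxybutanoate by Fráter–Seebach methylation; the acyl side chain is bought as (R)-2-methylbutanoic acid.

Assumption: bicyclic compounds are named with eudesmane numbering (H-5 α, 10-methyl β throughout); the SMILES in the compound list are binding.

**Route**

Step 1
Reactants: 1 2-chlorobuta-1,3-diene (chloroprene); 2 acetone
Product: 5 triethyl[(2-methyl-3-methylidenepent-4-en-2-yl)oxy]silane, via dienyl Grignard reagent 3 (not isolated), via magnesium alkoxide 4 (not isolated)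
Conditions: Mg, ZnCl2 (cat.), THF, reflux; 2, 0 °C; then Et3SiOTf, 0 °C to rt
Reagents that add atoms: triethylsilyl trifluoromethanesulfonate, CC[Si](CC)(CC)OS(=O)(=O)C(F)(F)F
Why: Grignard formation from the vinylic chloride, 1,2-addition to acetone and O-silylation of the alkoxide in one flask give the 2-substituted diene; no stereocentre is formed.

Step 2
Reactants: 6 methyl (3R)-3-hydroxybutanoate
Product: 8 methyl (2R,3R)-2-methyl-3-(triethylsilyloxy)butanoate, via anti hydroxy ester 7 (not isolated)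
Conditions: LiN(iPr)2 (2.2 equiv), THF, −78 to −20 °C; MeI, DMPU, −78 to 0 °C; then Et3SiCl, 0 °C to rt
Reagents that add atoms: iodomethane, CI; chlorotriethylsilane, CC[Si](CC)(CC)Cl
Why: Fráter–Seebach alkylation of the chelated dianion puts the new methyl anti to the hydroxyl (about 95:5, controlled by the bought centre), and the alkoxide is silylated in the same flask.

Step 3
Reactants: 8 methyl (2R,3R)-2-methyl-3-(triethylsilyloxy)butanoate; 9 2-(triphenyl-λ5-phosphanylidene)propanal
Product: 11 (2E,4S,5R)-2,4-dimethyl-5-(triethylsilyloxy)hex-2-enal, via silyloxy aldehyde 10 (not isolated)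
Conditions: iBu2AlH, CH2Cl2, −78 °C; MeOH quench; crude aldehyde, 9, toluene, 90 °C
Reagents that add atoms: none
Why: Half-reduction of the ester and Wittig olefination with the formyl-stabilised ylide give the (E)-2-methyl enal without touching the two existing stereocentres.

Step 4
Reactants: 11 (2E,4S,5R)-2,4-dimethyl-5-(triethylsilyloxy)hex-2-enal; 5 triethyl[(2-methyl-3-methylidenepent-4-en-2-yl)oxy]silane
Product: 12 (1R,6S)-1-methyl-6-[(2S,3R)-3-(triethylsilyloxy)butan-2-yl]-4-[2-(triethylsilyloxy)propan-2-yl]cyclohex-3-ene-1-carbaldehyde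
Conditions: Me2AlCl (0.3 equiv), CH2Cl2, −78 to −20 °C
Reagents that add atoms: none
Why: Lewis-acid-catalysed Diels–Alder reaction forms ring B with the diene substituent para to the formyl-bearing carbon, the E-alkene puts CHO and side chain trans (the later trans ring fusion), and with H-4 eclipsing the C=C (allylic 1,3-strain) the diene adds anti to the silyloxyethyl group, which sets C-10 and C-5.

Step 5
Reactants: 12 (1R,6S)-1-methyl-6-[(2S,3R)-3-(triethylsilyloxy)butan-2-yl]-4-[2-(triethylsilyloxy)propan-2-yl]cyclohex-3-ene-1-carbaldehyde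
Product: 14 (2R,3S)-3-[(1S,6R)-6-(hydroxymethyl)-3-(2-hydroxypropan-2-yl)-6-methylcyclohex-3-en-1-yl]butan-2-ol, via bis-silyl alcohol 13 (not isolated)
Conditions: NaBH4, MeOH–THF, 0 °C; then Bu4NF, THF, rt
Reagents that add atoms: none
Why: Hydride reduction of the aldehyde before fluoride desilylation avoids the lactol that a free 5-hydroxy aldehyde would form.

Step 6
Reactants: 14 (2R,3S)-3-[(1S,6R)-6-(hydroxymethyl)-3-(2-hydroxypropan-2-yl)-6-methylcyclohex-3-en-1-yl]butan-2-ol
Product: 15 (1R,6S)-4-(2-hydroxypropan-2-yl)-1-methyl-6-[(2S)-3-oxobutan-2-yl]cyclohex-3-ene-1-carbaldehyde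
Conditions: (COCl)2, DMSO, CH2Cl2, −78 °C; NEt3, −78 °C to rt
Reagents that add atoms: none
Why: Swern oxidation turns both the primary and the secondary alcohol into alkoxysulfonium salts before base is added, so the keto aldehyde forms without lactone formation and the tertiary alcohol is untouched.

Step 7
Reactants: 15 (1R,6S)-4-(2-hydroxypropan-2-yl)-1-methyl-6-[(2S)-3-oxobutan-2-yl]cyclohex-3-ene-1-carbaldehyde
Product: 16 11-hydroxy-4βH-eudesma-1,7-dien-3-one (4-methyl α)
Conditions: KOH, MeOH, 0 °C to rt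
Reagents that add atoms: none
Why: Intramolecular aldol condensation of the methyl ketone enolate onto the non-enolisable aldehyde closes ring A as the trans-fused enone (the only six-membered mode), and C-4 settles with its methyl equatorial.

Step 8
Reactants: 16 11-hydroxy-4βH-eudesma-1,7-dien-3-one
Product: 17 4α,11-dihydroxyeudesma-1,7-dien-3-one
Conditions: KN(SiMe3)2 (2.3 equiv), THF, −78 °C; racemic trans-2-(phenylsulfonyl)-3-phenyloxaziridine, −78 °C; NH4Cl
Reagents that add atoms: 2-(phenylsulfonyl)-3-phenyloxaziridine, O=S(=O)(c1ccccc1)N1OC1c1ccccc1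
Why: Davis enolate hydroxylation: only the α′ (C-4) enolate can form because C-10 is quaternary, and the oxidant enters from the α face, away from the axial 10-methyl, giving 4α-OH and 4β-methyl.

Step 9
Reactants: 17 4α,11-dihydroxyeudesma-1,7-dien-3-one
Product: 19 eudesm-7-ene-3β,4α,11-triol, via saturated hydroxy ketone 18 (not isolated)
Conditions: H2 (1 atm), RhCl(PPh3)3 (5 mol %), benzene–EtOH, rt; then NaBH4, 0 °C
Reagents that add atoms: none
Why: Homogeneous hydrogenation reduces only the disubstituted enone C=C, and NaBH4 then delivers hydride axially from the α face (the β face is blocked by the axial 4β-methyl), giving the equatorial 3β-alcohol.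

Step 10
Reactants: 19 eudesm-7-ene-3β,4α,11-triol; 20 (2R)-2-methylbutanoic acid
Product: 21 4α,11-dihydroxyeudesm-7-en-3β-yl (2R)-2-methylbutanoate
Conditions: DCC, DMAP (cat.), CH2Cl2, 0 °C to rt
Reagents that add atoms: none
Why: Steglich esterification acylates only the secondary 3β-hydroxyl; the two tertiary alcohols do not react and the acid stereocentre is bought.

Step 11
Reactants: 21 4α,11-dihydroxyeudesm-7-en-3β-yl (2R)-2-methylbutanoate
Product: 22 4α-hydroxy-8-oxoeudesm-7(11)-en-3β-yl (2R)-2-methylbutanoate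
Conditions: pyridinium chlorochromate (C5H5NH)[CrO3Cl] (3 equiv), 4 Å sieves, CH2Cl2, rt
Reagents that add atoms: pyridinium chlorochromate, [O-][Cr](=O)(=O)Cl.c1cc[nH+]cc1
Why: Dauben–Babler oxidative transposition: [3,3]-sigmatropic shift of the tertiary allylic chromate ester moves oxygen from C-11 to C-8 and oxidation gives the isopropylidene ketone; no stereocentre is formed.

Step 12
Reactants: 22 4α-hydroxy-8-oxoeudesm-7(11)-en-3β-yl (2R)-2-methylbutanoate
Product: 24 4α,11-dihydroxy-8-oxoeudesm-6-en-3β-yl (2R)-2-methylbutanoate, via allylic hydroperoxide 23 (not isolated)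
Conditions: O2, hν (visible), tetraphenylporphyrin (cat.), CH2Cl2, 0 °C; then PPh3
Reagents that add atoms: dioxygen, O=O
Why: Schenck ene reaction: singlet oxygen attacks the s-cis enone with abstraction of H-6 (on the ring CH2 geminal to the carbonyl, as pulegone-type enones do), placing the hydroperoxide on C-11 and the double bond at C-6/C-7, and PPh3 reduces it to the alcohol.

**Compound list**
1 | 2-chlorobuta-1,3-diene (chloroprene) | C=CC(Cl)=C | starting material
2 | acetone | CC(C)=O | starting material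
3 | buta-1,3-dien-2-ylmagnesium chloride | C=CC(=C)[Mg]Cl | intermediate
4 | chloromagnesium 2-methyl-3-methylidenepent-4-en-2-olate | C=CC(=C)C(C)(C)O[Mg]Cl | intermediate
5 | triethyl[(2-methyl-3-methylidenepent-4-en-2-yl)oxy]silane | C=CC(=C)C(C)(C)O[Si](CC)(CC)CC | intermediate
6 | methyl (3R)-3-hydroxybutanoate | C[C@@H](O)CC(=O)OC | starting material
7 | methyl (2R,3R)-3-hydroxy-2-methylbutanoate (present as its lithium alkoxide) | C[C@@H](O)[C@@H](C)C(=O)OC | intermediate
8 | methyl (2R,3R)-2-methyl-3-(triethylsilyloxy)butanoate | C[C@@H](O[Si](CC)(CC)CC)[C@@H](C)C(=O)OC | intermediate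
9 | 2-(triphenyl-λ5-phosphanylidene)propanal | CC(C=O)=P(c1ccccc1)(c1ccccc1)c1ccccc1 | starting material
10 | (2R,3R)-2-methyl-3-(triethylsilyloxy)butanal | C[C@@H](O[Si](CC)(CC)CC)[C@@H](C)C=O | intermediate
11 | (2E,4S,5R)-2,4-dimethyl-5-(triethylsilyloxy)hex-2-enal | C[C@@H](O[Si](CC)(CC)CC)[C@@H](C)/C=C(\C)C=O | intermediate
12 | (1R,6S)-1-methyl-6-[(2S,3R)-3-(triethylsilyloxy)butan-2-yl]-4-[2-(triethylsilyloxy)propan-2-yl]cyclohex-3-ene-1-carbaldehyde | O=C[C@]1(C)CC=C(C(C)(C)O[Si](CC)(CC)CC)C[C@H]1[C@H](C)[C@H](O[Si](CC)(CC)CC)C | intermediate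
13 | [(1R,6S)-1-methyl-6-[(2S,3R)-3-(triethylsilyloxy)butan-2-yl]-4-[2-(triethylsilyloxy)propan-2-yl]cyclohex-3-en-1-yl]methanol | OC[C@]1(C)CC=C(C(C)(C)O[Si](CC)(CC)CC)C[C@H]1[C@H](C)[C@H](O[Si](CC)(CC)CC)C | intermediate
14 | (2R,3S)-3-[(1S,6R)-6-(hydroxymethyl)-3-(2-hydroxypropan-2-yl)-6-methylcyclohex-3-en-1-yl]butan-2-ol | OC[C@]1(C)CC=C(C(C)(C)O)C[C@H]1[C@H](C)[C@H](O)C | intermediate
15 | (1R,6S)-4-(2-hydroxypropan-2-yl)-1-methyl-6-[(2S)-3-oxobutan-2-yl]cyclohex-3-ene-1-carbaldehyde | O=C[C@]1(C)CC=C(C(C)(C)O)C[C@H]1[C@H](C)C(C)=O | intermediate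
16 | 11-hydroxy-4βH-eudesma-1,7-dien-3-one | O=C1C=C[C@]2(C)CC=C(C(C)(C)O)C[C@H]2[C@@H]1C | intermediate
17 | 4α,11-dihydroxyeudesma-1,7-dien-3-one | O=C1C=C[C@]2(C)CC=C(C(C)(C)O)C[C@H]2[C@]1(C)O | intermediate
18 | 4α,11-dihydroxyeudesm-7-en-3-one | O=C1CC[C@]2(C)CC=C(C(C)(C)O)C[C@H]2[C@]1(C)O | intermediate
19 | eudesm-7-ene-3β,4α,11-triol | O[C@H]1CC[C@]2(C)CC=C(C(C)(C)O)C[C@H]2[C@]1(C)O | intermediate
20 | (2R)-2-methylbutanoic acid | CC[C@@H](C)C(=O)O | starting material
21 | 4α,11-dihydroxyeudesm-7-en-3β-yl (2R)-2-methylbutanoate | CC[C@@H](C)C(=O)O[C@H]1CC[C@]2(C)CC=C(C(C)(C)O)C[C@H]2[C@]1(C)O | intermediate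
22 | 4α-hydroxy-8-oxoeudesm-7(11)-en-3β-yl (2R)-2-methylbutanoate | CC[C@@H](C)C(=O)O[C@H]1CC[C@]2(C)CC(=O)C(=C(C)C)C[C@H]2[C@]1(C)O | intermediate
23 | 11-hydroperoxy-4α-hydroxy-8-oxoeudesm-6-en-3β-yl (2R)-2-methylbutanoate | CC[C@@H](C)C(=O)O[C@H]1CC[C@]2(C)CC(=O)C(C(C)(C)OO)=C[C@H]2[C@]1(C)O | intermediate
24 | 4α,11-dihydroxy-8-oxoeudesm-6-en-3β-yl (2R)-2-methylbutanoate | CC[C@@H](C)C(=O)O[C@H]1CC[C@]2(C)CC(=O)C(C(C)(C)O)=C[C@H]2[C@]1(C)O | target

**Step count**
Total: 12 steps. Longest linear sequence: 11 steps (steps 2 to 12, from 6); step 1 makes the diene.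

**Steps most likely to fail**

Step 4 (cycloaddition of a hindered, β-branched enal; face selectivity rests on allylic strain alone).

Step 8 (hydroxylation of a hindered, fully substituted enolate in the presence of a free tertiary alkoxide). The fallback sets out from 16 and comes back at 17 by radical-type α′-oxidation instead of enolate chemistry. Mn(OAc)3 in refluxing benzene gives 4α-acetoxy-11-hydroxyeudesma-1,7-dien-3-one F1, the acetate again entering anti to the angular methyl. K2CO3 in MeOH then removes the acetyl group to give 17.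

Step 12 (ene reaction of an electron-poor enone; rate and regioselectivity). The fallback sets out from 21 and comes back at 24, avoiding the exocyclic enone altogether. Hydroboration–oxidation (BH3·THF; NaBO3) from the α face gives 4α,8α,11-trihydroxy-7αH-eudesman-3β-yl (2R)-2-methylbutanoate F2. Dess–Martin oxidation gives 4α,11-dihydroxy-8-oxo-7αH-eudesman-3β-yl (2R)-2-methylbutanoate F3. IBX dehydrogenation (DMSO, 70 °C), which can only go toward C-6 because C-10 is quaternary, gives 24.

**Further compounds**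
F1 | step 8 | 4α-acetoxy-11-hydroxyeudesma-1,7-dien-3-one | O=C1C=C[C@]2(C)CC=C(C(C)(C)O)C[C@H]2[C@]1(C)OC(C)=O
F2 | step 12 | 4α,8α,11-trihydroxy-7αH-eudesman-3β-yl (2R)-2-methylbutanoate | CC[C@@H](C)C(=O)O[C@H]1CC[C@]2(C)C[C@H](O)[C@@H](C(C)(C)O)C[C@H]2[C@]1(C)O
F3 | step 12 | 4α,11-dihydroxy-8-oxo-7αH-eudesman-3β-yl (2R)-2-methylbutanoate | CC[C@@H](C)C(=O)O[C@H]1CC[C@]2(C)CC(=O)[C@@H](C(C)(C)O)C[C@H]2[C@]1(C)O
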